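**Retrosynthetic overview**
1. The twelve OH groups are carried as benzyl ethers and freed last. Dodecabenzyl ether 33 is cut at the ring C–O–ring D ether (Ullmann) into three-ring phenol 32 (A–B–C) and two-ring iodide 10 (D–E).
2. Ring C is added to the hindered two-ring phenol 25 (A–B) by SNAr on an ortho-fluorobenzaldehyde. The formyl carbon is then exchanged for the phenol oxygen by Baeyer–Villiger oxidation.
3. Ring A is built on the ring B oxygen instead of being coupled. Aryloxyacetate 16 and the methyl acetoacetate dianion undergo an intermolecular Claisen condensation; this key C–C bond becomes C2–C3 of ring A. The diketo ester goes to a pyranone, then to the carbocycle by intramolecular Claisen closure and aromatisation.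
4. Rings B, D and E all come from one block, 2,6-bis(benzyloxy)-4-bromophenol 4. D–E is joined by Chan–Lam coupling.
5. Ring order: rings B, C, D and E enter as benzene rings. Only ring A is formed, first as the pyranone (step 11), then as the benzene ring (step 13).

Assumption: the SMILES holds no stereocentre and the diaryl ether axes rotate freely, so the target is achiral and "single enantiomer" means the compound as drawn. Rings are lettered A to E from the 2,4,6-trihydroxyphenyl end to the 3,4,5-trihydroxyphenyl end.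

**Step 1**
Reactants: 1 4-bromo-2,6-difluorobenzaldehyde
Product: 2 2,6-bis(benzyloxy)-4-bromobenzaldehyde
Conditions: BnOH (2.3 equiv), NaH (2.3 equiv), THF, 0 °C; add 1, 0 → 50 °C
Reagents that add atoms: benzyl alcohol, OCc1ccccc1
Why: Double SNAr, in which both fluorides sit ortho to the formyl group and are displaced by benzyloxide far faster than the para bromide, while the di-ortho-substituted aldehyde resists hydride-transfer side reactions.

**Step 2**
Reactants: 2 2,6-bis(benzyloxy)-4-bromobenzaldehyde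
Product: 4 2,6-bis(benzyloxy)-4-bromophenol, via aryl formate 3 (not isolated)
Conditions: mCPBA (1.3 equiv), CH2Cl2, 0 °C → rt; then K2CO3 (0.2 equiv), MeOH, rt
Reagents that add atoms: mCPBA, OOC(=O)c1cccc(Cl)c1
Why: Baeyer–Villiger (Dakin-type) oxidation, in which the aryl group with two ortho alkoxy donors migrates in preference to hydrogen and mild methanolysis of the formate frees the phenol without touching bromide or benzyl ethers.

**Step 3**
Reactants: 4 2,6-bis(benzyloxy)-4-bromophenol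
Product: 5 1,2,3-tris(benzyloxy)-5-bromobenzene
Conditions: BnBr (1.2 equiv), K2CO3, DMF, 60 °C
Reagents that add atoms: benzyl bromide, BrCc1ccccc1
Why: Williamson ether synthesis on the phenoxide, which has no competing nucleophilic site.

**Step 4**
Reactants: 5 1,2,3-tris(benzyloxy)-5-bromobenzene
Product: 8 [3,4,5-tris(benzyloxy)phenyl]boronic acid, via aryllithium 6 (not isolated), via lithium aryl(triisopropoxy)borate 7 (not isolated)
Conditions: n-BuLi (1.05 equiv), THF, −78 °C; B(OiPr)3, −78 °C → rt; 1 M HCl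
Reagents that add atoms: triisopropyl borate, CC(C)OB(OC(C)C)OC(C)C; water, O
Why: Bromine–lithium exchange at −78 °C outruns benzylic deprotonation, and borate trapping followed by hydrolysis gives the boronic acid.

**Step 5**
Reactants: 4 2,6-bis(benzyloxy)-4-bromophenol; 8 [3,4,5-tris(benzyloxy)phenyl]boronic acid
Product: 9 1,3-bis(benzyloxy)-5-bromo-2-[3,4,5-tris(benzyloxy)phenoxy]benzene
Conditions: 8 (2 equiv), Cu(OAc)2 (1.0 equiv), pyridine (5 equiv), 4 Å MS, CH2Cl2, dry air, rt, 48 h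
Reagents that add atoms: none
Why: Chan–Lam–Evans O-arylation runs at room temperature, accepts di-ortho-substituted phenols and leaves the aryl bromide untouched, with air re-oxidising copper so that Cu(OAc)2 is returned.

**Step 6**
Reactants: 9 1,3-bis(benzyloxy)-5-bromo-2-[3,4,5-tris(benzyloxy)phenoxy]benzene
Product: 10 1,3-bis(benzyloxy)-5-iodo-2-[3,4,5-tris(benzyloxy)phenoxy]benzene
Conditions: CuI (10 mol %), NaI (2 equiv), trans-N,N'-dimethylcyclohexane-1,2-diamine (20 mol %), 1,4-dioxane, 110 °C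
Reagents that add atoms: sodium iodide, [Na+].[I-]
Why: Copper-catalysed aromatic Finkelstein reaction, driven by the low solubility of NaBr in dioxane, supplies the more reactive iodide for the last coupling.

**Step 7**
Reactants: 4 2,6-bis(benzyloxy)-4-bromophenol
Product: 11 1,3-bis(benzyloxy)-5-bromo-2-(methoxymethoxy)benzene
Conditions: NaH (1.2 equiv), MOMCl (1.3 equiv), THF–DMF, 0 °C → rt
Reagents that add atoms: chloromethyl methyl ether, COCCl
Why: Williamson-type O-alkylation gives a MOM acetal that survives organolithiums, enolates and alkoxides and can later be removed by mild acid beside benzyl ethers.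

**Step 8**
Reactants: 11 1,3-bis(benzyloxy)-5-bromo-2-(methoxymethoxy)benzene
Product: 14 3,5-bis(benzyloxy)-4-(methoxymethoxy)phenol, via aryllithium 12 (not isolated), via lithium aryl(trimethoxy)borate 13 (not isolated)
Conditions: n-BuLi (1.05 equiv), THF, −78 °C; B(OMe)3, −78 → 0 °C; AcOH, 30 % H2O2, 0 °C → rt
Reagents that add atoms: hydrogen peroxide, OO
Why: Bromine–lithium exchange, borate formation and oxidative 1,2-aryl shift from boron to oxygen (boronate oxidation) turn C–Br into C–OH at the unhindered position of ring B.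

**Step 9**
Reactants: 14 3,5-bis(benzyloxy)-4-(methoxymethoxy)phenol; 15 methyl bromoacetate
Product: 16 methyl 2-[3,5-bis(benzyloxy)-4-(methoxymethoxy)phenoxy]acetate
Conditions: K2CO3 (2 equiv), acetone, reflux
Reagents that add atoms: none
Why: Williamson ether synthesis of an unhindered phenoxide with a very reactive alpha-halo ester, which already makes the ring A–O–ring B bond.

**Step 10 (key step)**
Reactants: 16 methyl 2-[3,5-bis(benzyloxy)-4-(methoxymethoxy)phenoxy]acetate; 17 methyl acetoacetate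
Product: 19 methyl 6-[3,5-bis(benzyloxy)-4-(methoxymethoxy)phenoxy]-3,5-dioxohexanoate, via sodium lithium dianion 18 (not isolated)
Conditions: 17 (2.5 equiv), NaH then n-BuLi (2.5 equiv each), THF, 0 °C; add 16, −78 → 0 °C; AcOH quench
Reagents that add atoms: none
Why: Intermolecular Claisen condensation (Huckin–Weiler dianion acylation), in which the terminal carbanion of the dianion attacks the activated alpha-aryloxy ester and excess dianion deprotonates the more acidic diketo ester, making the C–C bond (later C2–C3 of ring A) irreversible.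

**Step 11**
Reactants: 19 methyl 6-[3,5-bis(benzyloxy)-4-(methoxymethoxy)phenoxy]-3,5-dioxohexanoate
Product: 20 6-{[3,5-bis(benzyloxy)-4-(methoxymethoxy)phenoxy]methyl}-4-hydroxy-2H-pyran-2-one
Conditions: DBU (1.2 equiv), toluene, 90 °C; citric acid work-up
Reagents that add atoms: none
Why: Base-induced enol lactonisation of a 3,5-dioxo ester, which loses methanol, fixes the cis arrangement of the chain and tells the C3 oxygen (later para oxygen of ring A) apart from the other two.

**Step 12**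
Reactants: 20 6-{[3,5-bis(benzyloxy)-4-(methoxymethoxy)phenoxy]methyl}-4-hydroxy-2H-pyran-2-one
Product: 21 4-(benzyloxy)-6-{[3,5-bis(benzyloxy)-4-(methoxymethoxy)phenoxy]methyl}-2H-pyran-2-one
Conditions: BnOH (1.2 equiv), PPh3 (1.3 equiv), DIAD (1.3 equiv), THF, 0 °C → rt
Reagents that add atoms: benzyl alcohol, OCc1ccccc1
Why: Mitsunobu etherification alkylates the acidic vinylogous acid on the 4-oxygen and avoids the C3-benzylation that benzyl halide and base can give.

**Step 13**
Reactants: 21 4-(benzyloxy)-6-{[3,5-bis(benzyloxy)-4-(methoxymethoxy)phenoxy]methyl}-2H-pyran-2-one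
Product: 23 5-(benzyloxy)-2-[3,5-bis(benzyloxy)-4-(methoxymethoxy)phenoxy]benzene-1,3-diol, via ring-opened benzyl enoate 22 (not isolated)
Conditions: NaOBn (3 equiv, from BnOH + NaH), THF, rt, 1 h; then toluene, 110 °C, Ar; AcOH quench
Reagents that add atoms: none
Why: Benzyloxide opens the enol lactone to the (E)-enoate 22 whose ester and keto side chain stay cis, the aryloxy-stabilised ketone enolate closes on the ester (intramolecular Claisen, Dieckmann type, forming C1–C6 of ring A), irreversible tautomerisation to the resorcinolate pulls the reversible equilibria forward, and any alkoxide exchange is degenerate because only benzyloxy groups are present.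

**Step 14**
Reactants: 23 5-(benzyloxy)-2-[3,5-bis(benzyloxy)-4-(methoxymethoxy)phenoxy]benzene-1,3-diol
Product: 24 1,3,5-tris(benzyloxy)-2-[3,5-bis(benzyloxy)-4-(methoxymethoxy)phenoxy]benzene
Conditions: BnBr (2.5 equiv), Cs2CO3 (3 equiv), DMF, rt → 40 °C
Reagents that add atoms: benzyl bromide, BrCc1ccccc1
Why: Williamson ether synthesis with loosely paired cesium phenoxides in DMF, which favours O- over C-benzylation of the electron-rich ring.

**Step 15**
Reactants: 24 1,3,5-tris(benzyloxy)-2-[3,5-bis(benzyloxy)-4-(methoxymethoxy)phenoxy]benzene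
Product: 25 2,6-bis(benzyloxy)-4-[2,4,6-tris(benzyloxy)phenoxy]phenol
Conditions: 2 M aq. HCl (cat.), MeOH–THF, 50 °C
Reagents that add atoms: none
Why: Acid-catalysed acetal exchange removes only the MOM group, since aryl benzyl ethers and diaryl ethers are inert to dilute acid.

**Step 16**
Reactants: 26 1,3,5-trifluorobenzene
Product: 27 1,3-bis(benzyloxy)-5-fluorobenzene
Conditions: BnOH (2.05 equiv), NaH (2.05 equiv), THF, 0 °C → rt until H2 stops; then 26, DMF, pressure tube, 80 °C
Reagents that add atoms: benzyl alcohol, OCc1ccccc1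
Why: Stepwise SNAr, in which each fluoride is activated by the meta fluorines and every exchange of F for OBn slows the next one, so that two equivalents of alkoxide stop at the difunctionalised stage.

**Step 17**
Reactants: 27 1,3-bis(benzyloxy)-5-fluorobenzene
Product: 29 2,4-bis(benzyloxy)-6-fluorobenzaldehyde, via iminium chloride 28 (not isolated)
Conditions: POCl3 (1.5 equiv), DMF, 0 → 70 °C; ice–water
Reagents that add atoms: N,N-dimethylformamide, CN(C)C=O; water, O
Why: Vilsmeier–Haack formylation goes mainly to the position para to one OBn and flanked by the small fluorine instead of the site between the two OBn groups, and the minor isomer is removed by crystallisation or chromatography.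

**Step 18**
Reactants: 25 2,6-bis(benzyloxy)-4-[2,4,6-tris(benzyloxy)phenoxy]phenol; 29 2,4-bis(benzyloxy)-6-fluorobenzaldehyde
Product: 30 2,4-bis(benzyloxy)-6-{2,6-bis(benzyloxy)-4-[2,4,6-tris(benzyloxy)phenoxy]phenoxy}benzaldehyde
Conditions: Cs2CO3 (1.5 equiv), DMF, 100 °C, Ar
Reagents that add atoms: none
Why: SNAr of an electron-rich phenoxide on a fluoride that is ortho to the formyl acceptor and meta to both alkoxy groups, which therefore do not put charge on the attacked carbon.

**Step 19**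
Reactants: 30 2,4-bis(benzyloxy)-6-{2,6-bis(benzyloxy)-4-[2,4,6-tris(benzyloxy)phenoxy]phenoxy}benzaldehyde
Product: 32 2,4-bis(benzyloxy)-6-{2,6-bis(benzyloxy)-4-[2,4,6-tris(benzyloxy)phenoxy]phenoxy}phenol, via three-ring formate 31 (not isolated)
Conditions: mCPBA (1.3 equiv), CH2Cl2, 0 °C → rt; then K2CO3 (0.2 equiv), MeOH–THF, rt, Ar
Reagents that add atoms: mCPBA, OOC(=O)c1cccc(Cl)c1
Why: Baeyer–Villiger (Dakin-type) oxidation, in which the ortho,ortho,para-trioxygenated aryl group migrates readily and methanolysis of the formate places the oxygen of ring C exactly where ring D must be attached.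

**Step 20**
Reactants: 32 2,4-bis(benzyloxy)-6-{2,6-bis(benzyloxy)-4-[2,4,6-tris(benzyloxy)phenoxy]phenoxy}phenol; 10 1,3-bis(benzyloxy)-5-iodo-2-[3,4,5-tris(benzyloxy)phenoxy]benzene
Product: 33 dodeca-O-benzyl ether of the target
Conditions: CuI (20 mol %), picolinic acid (40 mol %), K3PO4 (2 equiv), DMSO–1,4-dioxane 1:1, 90 °C, Ar
Reagents that add atoms: none
Why: Ligand-accelerated Ullmann diaryl ether coupling pairs the hindered phenol with an iodide whose reacting carbon has only hydrogens ortho to it, the partner arrangement this catalyst handles best, and argon protects the oxidisable phenoxide.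

**Step 21**
Reactants: 33 dodeca-O-benzyl ether of the target
Product: 34 CNP0227069.0
Conditions: H2 (1 atm), 10 % Pd/C, THF–MeOH 1:1, rt; filter under Ar, Sephadex LH-20
Reagents that add atoms: none
Why: Catalytic hydrogenolysis cleaves all twelve benzylic C–O bonds under neutral conditions and leaves the four diaryl ether bonds and the oxidation-prone polyphenol intact.

**Compound list**
1 | 4-bromo-2,6-difluorobenzaldehyde | O=Cc1c(F)cc(Br)cc1F | starting material
2 | 2,6-bis(benzyloxy)-4-bromobenzaldehyde | O=Cc1c(OCc2ccccc2)cc(Br)cc1OCc1ccccc1 | intermediate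
3 | 2,6-bis(benzyloxy)-4-bromophenyl formate | O=COc1c(OCc2ccccc2)cc(Br)cc1OCc1ccccc1 | intermediate
4 | 2,6-bis(benzyloxy)-4-bromophenol | Oc1c(OCc2ccccc2)cc(Br)cc1OCc1ccccc1 | intermediate
5 | 1,2,3-tris(benzyloxy)-5-bromobenzene | Brc1cc(OCc2ccccc2)c(OCc2ccccc2)c(OCc2ccccc2)c1 | intermediate
6 | [3,4,5-tris(benzyloxy)phenyl]lithium | [Li]c1cc(OCc2ccccc2)c(OCc2ccccc2)c(OCc2ccccc2)c1 | intermediate
7 | lithium triisopropoxy[3,4,5-tris(benzyloxy)phenyl]borate | [Li+].CC(C)O[B-](OC(C)C)(OC(C)C)c1cc(OCc2ccccc2)c(OCc2ccccc2)c(OCc2ccccc2)c1 | intermediate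
8 | [3,4,5-tris(benzyloxy)phenyl]boronic acid | OB(O)c1cc(OCc2ccccc2)c(OCc2ccccc2)c(OCc2ccccc2)c1 | intermediate
9 | 1,3-bis(benzyloxy)-5-bromo-2-[3,4,5-tris(benzyloxy)phenoxy]benzene | Brc1cc(OCc2ccccc2)c(Oc2cc(OCc3ccccc3)c(OCc3ccccc3)c(OCc3ccccc3)c2)c(OCc2ccccc2)c1 | intermediate
10 | 1,3-bis(benzyloxy)-5-iodo-2-[3,4,5-tris(benzyloxy)phenoxy]benzene | Ic1cc(OCc2ccccc2)c(Oc2cc(OCc3ccccc3)c(OCc3ccccc3)c(OCc3ccccc3)c2)c(OCc2ccccc2)c1 | intermediate
11 | 1,3-bis(benzyloxy)-5-bromo-2-(methoxymethoxy)benzene | COCOc1c(OCc2ccccc2)cc(Br)cc1OCc1ccccc1 | intermediate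
12 | [3,5-bis(benzyloxy)-4-(methoxymethoxy)phenyl]lithium | [Li]c1cc(OCc2ccccc2)c(OCOC)c(OCc2ccccc2)c1 | intermediate
13 | lithium [3,5-bis(benzyloxy)-4-(methoxymethoxy)phenyl]trimethoxyborate | [Li+].CO[B-](OC)(OC)c1cc(OCc2ccccc2)c(OCOC)c(OCc2ccccc2)c1 | intermediate
14 | 3,5-bis(benzyloxy)-4-(methoxymethoxy)phenol | Oc1cc(OCc2ccccc2)c(OCOC)c(OCc2ccccc2)c1 | intermediate
15 | methyl bromoacetate | COC(=O)CBr | starting material
16 | methyl 2-[3,5-bis(benzyloxy)-4-(methoxymethoxy)phenoxy]acetate | COC(=O)COc1cc(OCc2ccccc2)c(OCOC)c(OCc2ccccc2)c1 | intermediate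
17 | methyl acetoacetate | CC(=O)CC(=O)OC | starting material
18 | sodium lithium dianion of methyl acetoacetate | [Na+].[Li+].[CH2-]C(=O)[CH-]C(=O)OC | intermediate
19 | methyl 6-[3,5-bis(benzyloxy)-4-(methoxymethoxy)phenoxy]-3,5-dioxohexanoate | COC(=O)CC(=O)CC(=O)COc1cc(OCc2ccccc2)c(OCOC)c(OCc2ccccc2)c1 | intermediate
20 | 6-{[3,5-bis(benzyloxy)-4-(methoxymethoxy)phenoxy]methyl}-4-hydroxy-2H-pyran-2-one | O=c1cc(O)cc(COc2cc(OCc3ccccc3)c(OCOC)c(OCc3ccccc3)c2)o1 | intermediate
21 | 4-(benzyloxy)-6-{[3,5-bis(benzyloxy)-4-(methoxymethoxy)phenoxy]methyl}-2H-pyran-2-one | O=c1cc(OCc2ccccc2)cc(COc2cc(OCc3ccccc3)c(OCOC)c(OCc3ccccc3)c2)o1 | intermediate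
22 | benzyl (2E)-3-(benzyloxy)-6-[3,5-bis(benzyloxy)-4-(methoxymethoxy)phenoxy]-5-oxohex-2-enoate (present as its sodium enolate) | O=C(OCc1ccccc1)/C=C(/OCc1ccccc1)CC(=O)COc1cc(OCc2ccccc2)c(OCOC)c(OCc2ccccc2)c1 | intermediate
23 | 5-(benzyloxy)-2-[3,5-bis(benzyloxy)-4-(methoxymethoxy)phenoxy]benzene-1,3-diol | Oc1cc(OCc2ccccc2)cc(O)c1Oc1cc(OCc2ccccc2)c(OCOC)c(OCc2ccccc2)c1 | intermediate
24 | 1,3,5-tris(benzyloxy)-2-[3,5-bis(benzyloxy)-4-(methoxymethoxy)phenoxy]benzene | COCOc1c(OCc2ccccc2)cc(Oc2c(OCc3ccccc3)cc(OCc3ccccc3)cc2OCc2ccccc2)cc1OCc1ccccc1 | intermediate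
25 | 2,6-bis(benzyloxy)-4-[2,4,6-tris(benzyloxy)phenoxy]phenol | Oc1c(OCc2ccccc2)cc(Oc2c(OCc3ccccc3)cc(OCc3ccccc3)cc2OCc2ccccc2)cc1OCc1ccccc1 | intermediate
26 | 1,3,5-trifluorobenzene | Fc1cc(F)cc(F)c1 | starting material
27 | 1,3-bis(benzyloxy)-5-fluorobenzene | Fc1cc(OCc2ccccc2)cc(OCc2ccccc2)c1 | intermediate
28 | [2,4-bis(benzyloxy)-6-fluorobenzylidene]dimethyliminium chloride | C[N+](C)=Cc1c(F)cc(OCc2ccccc2)cc1OCc1ccccc1.[Cl-] | intermediate
29 | 2,4-bis(benzyloxy)-6-fluorobenzaldehyde | O=Cc1c(F)cc(OCc2ccccc2)cc1OCc1ccccc1 | intermediate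
30 | 2,4-bis(benzyloxy)-6-{2,6-bis(benzyloxy)-4-[2,4,6-tris(benzyloxy)phenoxy]phenoxy}benzaldehyde | O=Cc1c(OCc2ccccc2)cc(OCc2ccccc2)cc1Oc1c(OCc2ccccc2)cc(Oc2c(OCc3ccccc3)cc(OCc3ccccc3)cc2OCc2ccccc2)cc1OCc1ccccc1 | intermediate
31 | 2,4-bis(benzyloxy)-6-{2,6-bis(benzyloxy)-4-[2,4,6-tris(benzyloxy)phenoxy]phenoxy}phenyl formate | O=COc1c(OCc2ccccc2)cc(OCc2ccccc2)cc1Oc1c(OCc2ccccc2)cc(Oc2c(OCc3ccccc3)cc(OCc3ccccc3)cc2OCc2ccccc2)cc1OCc1ccccc1 | intermediate
32 | 2,4-bis(benzyloxy)-6-{2,6-bis(benzyloxy)-4-[2,4,6-tris(benzyloxy)phenoxy]phenoxy}phenol | Oc1c(OCc2ccccc2)cc(OCc2ccccc2)cc1Oc1c(OCc2ccccc2)cc(Oc2c(OCc3ccccc3)cc(OCc3ccccc3)cc2OCc2ccccc2)cc1OCc1ccccc1 | intermediate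
33 | dodeca-O-benzyl ether of the target (every OH of 34 as OCH2Ph) | c5ccccc5COc1cc(OCc5ccccc5)c(Oc2cc(OCc5ccccc5)c(Oc3cc(OCc5ccccc5)cc(OCc5ccccc5)c3Oc3cc(OCc5ccccc5)c(Oc4cc(OCc5ccccc5)c(OCc5ccccc5)c(OCc5ccccc5)c4)c(OCc5ccccc5)c3)c(OCc5ccccc5)c2)c(OCc5ccccc5)c1 | intermediate
34 | CNP0227069.0, 2-{4-[2-(3,5-dihydroxy-4-(3,4,5-trihydroxyphenoxy)phenoxy)-3,5-dihydroxyphenoxy]-3,5-dihydroxyphenoxy}benzene-1,3,5-triol (achiral) | Oc1cc(O)c(Oc2cc(O)c(Oc3cc(O)cc(O)c3Oc3cc(O)c(Oc4cc(O)c(O)c(O)c4)c(O)c3)c(O)c2)c(O)c1 | target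

**Step count**
Total step count: 21.
Longest linear sequence: 15 steps (1, 2, 7, 8, 9, 10, 11, 12, 13, 14, 15, 18, 19, 20, 21).

**Three steps most likely to fail**

**Step 13 (ring A closure).** The most acidic position of 22 is C4–H. Its vinylogous enolate deactivates the ester, and the C6 enolate that must attack is only a minor partner. The closure therefore needs heat and may stall or erode the benzyl ethers.

The fallback sets out from 14 and comes back at 24. It moves the ring-closing nucleophile to a doubly activated carbon. Phenol 14 is O-alkylated with methyl 4-chloroacetoacetate (NaH 2.2 equiv, THF, 50 °C) to methyl 4-[3,5-bis(benzyloxy)-4-(methoxymethoxy)phenoxy]-3-oxobutanoate F1. Me3SiCl and Et3N convert it to the (Z)-silyl enol ether F2, and LDA then Me3SiCl at −78 °C give the 4-aryloxy-1-methoxy-1,3-bis(trimethylsilyloxy)buta-1,3-diene F3. This masked dianion is acylated at its aryloxy-bearing terminus by methyl malonyl chloride (CH2Cl2, −78 → 20 °C, Claisen-type C-acylation) to dimethyl 4-aryloxy-3,5-dioxoheptanedioate F4. NaOMe in MeOH then closes ring A from the beta-keto ester carbon C2 onto the C7 ester (Dieckmann) to methyl 3-aryloxy-2,4,6-trihydroxybenzoate F5. Aqueous KOH at reflux under Ar, followed by acidification to pH 5, removes the ester as CO2 and gives 2-aryloxybenzene-1,3,5-triol F6. BnBr (3.5 equiv) and Cs2CO3 in DMF give 24.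

**Step 18 (SNAr of the di-ortho-substituted phenoxide).** The two alkoxy donors weaken the formyl acceptor of 29, and the nucleophile is crowded.

The fallback sets out from 25 and comes back at 30. It replaces the uncatalysed substitution by a copper-catalysed coupling of an ortho-formyl aryl bromide. Commercial 5-bromoresorcinol is benzylated (BnBr, K2CO3, DMF) to 1,3-bis(benzyloxy)-5-bromobenzene F7. This is formylated ortho to bromine (POCl3, DMF, through the iminium chloride F8) to 2,4-bis(benzyloxy)-6-bromobenzaldehyde F9. F9 is joined to 25 with CuI (20 mol %), picolinic acid (40 mol %) and K3PO4 in DMSO at 90 °C. The neighbouring carbonyl group speeds oxidative addition to monovalent copper, and the product is 30.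

**Step 20 (Ullmann coupling of 32).** The phenol is flanked by OBn and by a bulky aryloxy group that itself carries two ortho substituents, and iodide 10 is electron-rich.

The fallback sets out from 32 and comes back at 33. It adds rings D and E one at a time with an electron-poor partner. Phenol 32 is arylated with the para-formyl bromide 2 (CuI 10 mol %, picolinic acid 20 mol %, K3PO4, DMSO, 90 °C), which the formyl group makes far more reactive than 10, to the four-ring aldehyde F10. mCPBA gives the four-ring formate F11, and K2CO3 in MeOH gives the four-ring phenol F12. This phenol is flanked only by two OBn groups, like 4. Chan–Lam coupling of F12 with boronic acid 8 under the conditions of step 5 gives 33.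

**Further compounds**
F1 | step 13 | methyl 4-[3,5-bis(benzyloxy)-4-(methoxymethoxy)phenoxy]-3-oxobutanoate | COC(=O)CC(=O)COc1cc(OCc2ccccc2)c(OCOC)c(OCc2ccccc2)c1
F2 | step 13 | methyl (2Z)-4-[3,5-bis(benzyloxy)-4-(methoxymethoxy)phenoxy]-3-(trimethylsilyloxy)but-2-enoate | COC(=O)/C=C(\O[Si](C)(C)C)COc1cc(OCc2ccccc2)c(OCOC)c(OCc2ccccc2)c1
F3 | step 13 | 4-[3,5-bis(benzyloxy)-4-(methoxymethoxy)phenoxy]-1-methoxy-1,3-bis(trimethylsilyloxy)buta-1,3-diene (E/Z mixture) | COC(O[Si](C)(C)C)=CC(O[Si](C)(C)C)=COc1cc(OCc2ccccc2)c(OCOC)c(OCc2ccccc2)c1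
F4 | step 13 | dimethyl 4-[3,5-bis(benzyloxy)-4-(methoxymethoxy)phenoxy]-3,5-dioxoheptanedioate | COC(=O)CC(=O)C(Oc1cc(OCc2ccccc2)c(OCOC)c(OCc2ccccc2)c1)C(=O)CC(=O)OC
F5 | step 13 | methyl 3-[3,5-bis(benzyloxy)-4-(methoxymethoxy)phenoxy]-2,4,6-trihydroxybenzoate | COC(=O)c1c(O)cc(O)c(Oc2cc(OCc3ccccc3)c(OCOC)c(OCc3ccccc3)c2)c1O
F6 | step 13 | 2-[3,5-bis(benzyloxy)-4-(methoxymethoxy)phenoxy]benzene-1,3,5-triol | Oc1cc(O)c(Oc2cc(OCc3ccccc3)c(OCOC)c(OCc3ccccc3)c2)c(O)c1
F7 | step 18 | 1,3-bis(benzyloxy)-5-bromobenzene | Brc1cc(OCc2ccccc2)cc(OCc2ccccc2)c1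
F8 | step 18 | [2,4-bis(benzyloxy)-6-bromobenzylidene]dimethyliminium chloride | C[N+](C)=Cc1c(Br)cc(OCc2ccccc2)cc1OCc1ccccc1.[Cl-]
F9 | step 18 | 2,4-bis(benzyloxy)-6-bromobenzaldehyde | O=Cc1c(Br)cc(OCc2ccccc2)cc1OCc1ccccc1
F10 | step 20 | 2,6-bis(benzyloxy)-4-(2,4-bis(benzyloxy)-6-{2,6-bis(benzyloxy)-4-[2,4,6-tris(benzyloxy)phenoxy]phenoxy}phenoxy)benzaldehyde | O=Cc1c(OCc2ccccc2)cc(Oc2c(OCc3ccccc3)cc(OCc3ccccc3)cc2Oc2c(OCc3ccccc3)cc(Oc3c(OCc4ccccc4)cc(OCc4ccccc4)cc3OCc3ccccc3)cc2OCc2ccccc2)cc1OCc1ccccc1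
F11 | step 20 | 2,6-bis(benzyloxy)-4-(2,4-bis(benzyloxy)-6-{2,6-bis(benzyloxy)-4-[2,4,6-tris(benzyloxy)phenoxy]phenoxy}phenoxy)phenyl formate | O=COc1c(OCc2ccccc2)cc(Oc2c(OCc3ccccc3)cc(OCc3ccccc3)cc2Oc2c(OCc3ccccc3)cc(Oc3c(OCc4ccccc4)cc(OCc4ccccc4)cc3OCc3ccccc3)cc2OCc2ccccc2)cc1OCc1ccccc1
F12 | step 20 | 2,6-bis(benzyloxy)-4-(2,4-bis(benzyloxy)-6-{2,6-bis(benzyloxy)-4-[2,4,6-tris(benzyloxy)phenoxy]phenoxy}phenoxy)phenol | Oc1c(OCc2ccccc2)cc(Oc2c(OCc3ccccc3)cc(OCc3ccccc3)cc2Oc2c(OCc3ccccc3)cc(Oc3c(OCc4ccccc4)cc(OCc4ccccc4)cc3OCc3ccccc3)cc2OCc2ccccc2)cc1OCc1ccccc1
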